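C2–C3 is cut back to an aldehyde and a propynyl Grignard, C1–C2 and the C1–O bond to a C1 ketone (methylenation, then dihydroxylation), the C5 ester to isovaleric acid, and the lactone O–C6 bond with the C5–O bond to a C5=C6 enone carrying a C12 acid; last, C1–C5 and C5–C6 are cut and C5 leaves as a one-carbon unit.
The last cut rests on the cycloheptane C1/C5/C6/C7/C8/C9/C10: C7 with its branch C11–C13, C10 with its methyl and the oxygenated C1 are the isopropenyl carbon, the methyl-bearing carbon and the carbonyl carbon of (R)-carvone, so only C5 has to be inserted between C1 and C6.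
Forward, the C9–C10 alkene of carvone is first turned into C9–O/C10–H, so that the enlarged ring holds a single enone; the six-membered ring then becomes the seven-membered ring by cyclopropanation of the kinetic silyl enol ether and FeCl3 opening.
The lactone ring follows by epoxidation of C5=C6 and attack of the C12 acid on C6; C2 and then C3–C4–C15 are attached to C1 last.
Stereochemistry: C7 from carvone; C9 from epoxidation of carvone trans to isopropenyl; C5 and C6 from enone epoxidation anti to C7 and inversion at C6; C10 by equilibration of the bicyclic ketone; C1 by osmylation anti to the C5 ester; the (Z)-alkene by semihydrogenation.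

Key step: step 5

Remark: the skeleton numbering of the target (ring C1–C5–C6–C7–C8–C9–C10, branch C11–C13 on C7, C14 methyl on C10, chain C2–C3–C4–C15 on C1) is used for all intermediates, α is the ring face of the C7–C11 bond and β the other face; C10, α to the ketone, is drawn as expected from step 2 until it is corrected in step 11, and drift at this centre before step 11 is assumed to be without consequence.

Step 1
Reactants: 1 (R)-(−)-carvone
Product: 2 carvone oxide, (1R,4R,6R)-1-methyl-4-(prop-1-en-2-yl)-7-oxabicyclo[4.1.0]heptan-2-one (9β,10β-epoxide, trans to isopropenyl)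
Conditions: 30% H2O2, NaOH (aq), MeOH, 0 °C
Reagents that add atoms: hydrogen peroxide, OO
Why: Weitz–Scheffer nucleophilic epoxidation, in which hydroperoxide adds to C9 of the enone anti to the C7 isopropenyl group, so the epoxide should form on the β face as is usual for carvone.

Step 2
Reactants: 2 carvone oxide
Product: 3 (2R,3R,5R)-3-hydroxy-2-methyl-5-(prop-1-en-2-yl)cyclohexan-1-one (9β-hydroxy, 10β-methyl)
Conditions: SmI2 (2.2 equiv), THF/MeOH, −90 °C
Reagents that add atoms: none
Why: Reductive cleavage of the α,β-epoxy ketone by SmI2 (divalent samarium) breaks the C10–O bond of the ketyl and leaves the C9 carbinol untouched, while protonation of the enolate anti to the axial C9–O bond should place the methyl cis to the hydroxyl (this centre is reset in step 11).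

Step 3
Reactants: 3 hydroxy ketone
Product: 4 (2R,3R,5R)-3-(tert-butyldiphenylsilyloxy)-2-methyl-5-(prop-1-en-2-yl)cyclohexan-1-one
Conditions: TBDPSCl, imidazole, DMF, rt
Reagents that add atoms: tert-butyl(chloro)diphenylsilane, CC(C)(C)[Si](Cl)(c1ccccc1)c1ccccc1
Why: Silyl ether formation with imidazole as base and nucleophilic catalyst; the TBDPS group is chosen because it should survive FeCl3, aqueous base and the acid of step 11.

Step 4
Reactants: 4 silyl ether ketone
Product: 5 trimethylsilyl enol ether (C1=C6) of 4, tert-butyl{[(1R,2R,5R)-2-methyl-5-(prop-1-en-2-yl)-3-(trimethylsilyloxy)cyclohex-3-en-1-yl]oxy}diphenylsilane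
Conditions: LiN(i-Pr)2, THF, −78 °C; TMSCl, Et3N, −78 → 0 °C
Reagents that add atoms: chlorotrimethylsilane, C[Si](C)(C)Cl
Why: Kinetic enolate formation, in which the hindered amide removes a proton from the C6 methylene rather than from the tertiary C10, followed by O-silylation, fixes the C1=C6 enol ether that directs the later insertion between C1 and C6; no stereocentre is touched.

Step 5
Reactants: 5 silyl enol ether; 6 diiodomethane
Product: 9 (4R,6R,7R)-6-(tert-butyldiphenylsilyloxy)-7-methyl-4-(prop-1-en-2-yl)cyclohept-2-en-1-one, via siloxycyclopropane 7 (not isolated), via β-chloro ketone 8 (not isolated)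
Conditions: Et2Zn, CH2I2, toluene, 0 °C → rt; FeCl3, DMF, 0 °C → rt; NaOAc, MeOH, reflux
Reagents that add atoms: diiodomethane (6), ICI
Why: The zinc carbenoid from Et2Zn and CH2I2 transfers a methylene group in a concerted [2+1] step (Simmons–Smith cyclopropanation) to the siloxy alkene C1=C6, which forms C1–C5 and C5–C6 and closes the three-membered ring of a 1-siloxybicyclo[4.1.0]heptane by cycloaddition. FeCl3 (trivalent iron) then oxidises this cyclopropyl silyl ether by one electron, the bond shared by the two rings (C1–C6) fragments and the secondary C6 radical takes up chlorine, so the seven-membered ring is not closed by a cyclisation but arises by ring enlargement of the bicycle; the closest known reaction type is the FeCl3-mediated conversion of cycloalkanone silyl enol ethers, by way of their cyclopropanes, into the next larger 2-cycloalkenones. NaOAc then removes HCl across C5–C6 (E1cB) and leaves the conjugated C5=C6 enone. No lasting stereocentre is created, since the cyclopropane carbons and the chlorinated C6 all end as sp2 or CH2 centres, and C7, C9 and C10 are not involved. The step needs methylene transfer to the enol ether and not to the isopropenyl group, which the much higher nucleophilicity of the siloxy alkene should secure when the carbenoid is not used in large excess. It also needs cleavage of the internal and not an external cyclopropane bond, which is favoured because only this mode gives a secondary radical and the enlarged-ring ketone.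

Step 6
Reactants: 9 cycloheptenone
Product: 10 (4R,6R,7R)-6-(tert-butyldiphenylsilyloxy)-4-(3-chloroprop-1-en-2-yl)-7-methylcyclohept-2-en-1-one
Conditions: Ca(OCl)2, CO2 (dry ice), CH2Cl2/H2O, 0 °C
Reagents that add atoms: calcium hypochlorite, [Ca+2].[O-]Cl.[O-]Cl
Why: Ene-type allylic chlorination by HOCl made in situ attacks the terminus of the electron-rich isopropenyl alkene and removes a methyl proton to give the transposed 2-(chloromethyl)allyl unit, as on carvone itself, while the electron-poor enone alkene should not react.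

Step 7
Reactants: 10 allylic chloride
Product: 11 2-[(1R,5R,6R)-6-(tert-butyldiphenylsilyloxy)-5-methyl-4-oxocyclohept-2-en-1-yl]prop-2-enal
Conditions: N-methylmorpholine N-oxide, NaI (cat.), MeCN, rt
Reagents that add atoms: N-methylmorpholine N-oxide, C[N+]1([O-])CCOCC1
Why: Kornblum-type oxidation with an amine N-oxide, in which the N-oxide oxygen displaces the allylic halide (SN2) and loss of N-methylmorpholine gives the 2-substituted acrolein without touching the enone.

Step 8
Reactants: 11 enal
Product: 12 2-[(1R,5R,6R)-6-(tert-butyldiphenylsilyloxy)-5-methyl-4-oxocyclohept-2-en-1-yl]prop-2-enoic acid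
Conditions: NaClO2, NaH2PO4, 2-methyl-2-butene, t-BuOH/H2O, 0 °C → rt
Reagents that add atoms: sodium chlorite, [Na+].[O-]Cl=O
Why: Pinnick oxidation converts the unsaturated aldehyde chemoselectively into the acrylic acid, the alkene scavenger trapping HOCl before it can add to the substrate.

Step 9
Reactants: 12 enone acid
Product: 14 hydroxy lactone ketone (C1 ketone, 5β-hydroxy, 6α-O/7α-C11 cis-fused α-methylene-γ-lactone, 9β-OTBDPS, 10β-methyl), via epoxy acid 13 (not isolated)
Conditions: 30% H2O2, NaOH (aq), MeOH, 0 °C; then aq HCl to pH 2, CSA (cat.), CH2Cl2, rt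
Reagents that add atoms: hydrogen peroxide, OO
Why: Weitz–Scheffer epoxidation of the only enone places hydroperoxide on C6 anti to the adjacent C7 substituent (β-epoxide, the acrylate salt being inert), and on acidification the C12 acid opens the epoxide by 5-exo attack at C6 from the α face with inversion, which sets the cis-fused lactone and the trans 5β-hydroxyl in one operation.

Step 10
Reactants: 14 hydroxy lactone ketone; 15 isovaleric acid
Product: 16 5-O-isovalerate of 14 (10β-methyl)
Conditions: EDC·HCl, DMAP (cat.), CH2Cl2, 0 °C → rt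
Reagents that add atoms: isovaleric acid (15), CC(C)CC(=O)O
Why: Steglich esterification of the only free hydroxyl, run cold with catalytic DMAP so that the β-acyloxy ketone meets no stronger base.

Step 11
Reactants: 16 isovalerate (10β-methyl)
Product: 17 isovalerate with 10α-methyl (C1 ketone, 5β-isovaleryloxy, 6α,7α-fused α-methylene-γ-lactone, 9β-OTBDPS)
Conditions: p-TsOH (anhydrous, 0.2 equiv), toluene, 60 °C
Reagents that add atoms: none
Why: Acid-catalysed keto–enol equilibration through the more substituted C1=C10 enol should epimerise C10 to the isomer whose twist-chair keeps the C5 ester, the C6 oxygen, the C9 silyl ether and the C10 methyl all equatorial (only the C7–C11 bond axial, methyl trans to the C9 oxygen), and acid is used because a base would expel the lactone oxygen from C6 by E1cB.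

Step 12
Reactants: 17 ketone
Product: 18 1-methylidene compound (exocyclic C1=C2H2, otherwise as 17)
Conditions: Tebbe reagent Cp2Ti(μ-CH2)(μ-Cl)AlMe2 (1.1 equiv), pyridine (cat.), THF/toluene, −40 → 0 °C
Reagents that add atoms: Tebbe reagent, C[Al-]1(C)C[Ti]([Cl+]1)(C2C=CC=C2)C3C=CC=C3
Why: Tebbe methylenation proceeds by [2+2] addition of Cp2Ti=CH2, released from the chloride-bridged Ti–CH2–Al reagent by pyridine, to the ketone and cycloreversion under non-basic conditions, so C5 and C10 should keep their configuration, and at low temperature with little excess the ketone should react before the ester and lactone carbonyls.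

Step 13
Reactants: 18 exocyclic alkene
Product: 19 diol (1α-hydroxy, 1β-hydroxymethyl, otherwise as 18)
Conditions: OsO4 (5 mol %), N-methylmorpholine N-oxide, acetone/H2O, 0 °C → rt
Reagents that add atoms: osmium tetroxide (catalytic oxygen carrier), O=[Os](=O)(=O)=O; N-methylmorpholine N-oxide, C[N+]1([O-])CCOCC1; water, O
Why: Upjohn dihydroxylation should take the electron-rich exocyclic alkene before the electron-poor lactone methylene, and osmylation anti to the allylic C5 acyloxy group (the usual sense for allylic ethers and esters, reinforced by the 9β silyl ether) should deliver the tertiary hydroxyl to the α face of C1 and leave C2 on the β face.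

Step 14
Reactants: 19 diol
Product: 20 α-hydroxy aldehyde (1α-hydroxy, 1β-formyl)
Conditions: SO3·pyridine, DMSO, i-Pr2NEt, CH2Cl2, 0 °C
Reagents that add atoms: none
Why: Parikh–Doering oxidation (activated DMSO) can only oxidise the primary hydroxyl, and the cold, brief conditions should avoid α-ketol rearrangement of the aldehyde, which is used at once.

Step 15
Reactants: 20 α-hydroxy aldehyde; 21 1-propynylmagnesium bromide
Product: 22 propargylic diol (1α-hydroxy, 1β-(1-hydroxybut-2-yn-1-yl), both C2 epimers)
Conditions: 1-propynylmagnesium bromide (2.5 equiv), THF, −78 °C; aq NH4Cl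
Reagents that add atoms: 1-propynylmagnesium bromide (21), CC#C[Mg]Br
Why: Grignard addition of the alkynyl reagent to the aldehyde at −78 °C should be far faster than attack on ester or lactone; one equivalent is used up by the tertiary hydroxyl and the new C2 configuration is irrelevant because C2 is oxidised in step 17.

Step 16
Reactants: 22 propargylic diol
Product: 23 triol (9β-hydroxyl set free)
Conditions: HF·pyridine, pyridine, THF, 0 °C → rt
Reagents that add atoms: none
Why: Fluoride-driven cleavage of the silyl ether (Si–F bond formation) under buffered conditions should leave esters, lactone and alkyne alone, and is placed here because this diol is the most robust late intermediate.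

Step 17
Reactants: 23 triol
Product: 24 ynone (1β-but-2-ynoyl, 1α,9β-dihydroxy)
Conditions: MnO2 (activated), CH2Cl2, rt
Reagents that add atoms: none
Why: MnO2 oxidation is selective for activated (here propargylic) alcohols, so the C2 carbinol should give the ynone while the saturated C9 secondary and the C1 tertiary hydroxyl remain.

Step 18
Reactants: 24 ynone
Product: 25 CNP0186412.2, the target
Conditions: H2 (1 atm), Pd/CaCO3 poisoned with Pb(OAc)2, quinoline, EtOAc, 0 °C
Reagents that add atoms: none
Why: Lindlar semihydrogenation delivers H2 syn on the poisoned palladium surface and should stop at the (Z)-enone, the quinoline-poisoned catalyst not reducing the 1,1-disubstituted lactone methylene on the time scale of alkyne reduction.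

Compound list
1 | (R)-(−)-carvone | O=C1C[C@H](C(C)=C)CC=C1C | starting material
2 | carvone oxide, (1R,4R,6R)-1-methyl-4-(prop-1-en-2-yl)-7-oxabicyclo[4.1.0]heptan-2-one | O=C1C[C@H](C(C)=C)C[C@H]2O[C@@]12C | intermediate
3 | (2R,3R,5R)-3-hydroxy-2-methyl-5-(prop-1-en-2-yl)cyclohexan-1-one | O=C1C[C@H](C(C)=C)C[C@@H](O)[C@H]1C | intermediate
4 | (2R,3R,5R)-3-(tert-butyldiphenylsilyloxy)-2-methyl-5-(prop-1-en-2-yl)cyclohexan-1-one | O=C1C[C@H](C(C)=C)C[C@@H](O[Si](c2ccccc2)(c2ccccc2)C(C)(C)C)[C@H]1C | intermediate
5 | trimethylsilyl enol ether (C1=C6) of 4, tert-butyl{[(1R,2R,5R)-2-methyl-5-(prop-1-en-2-yl)-3-(trimethylsilyloxy)cyclohex-3-en-1-yl]oxy}diphenylsilane | C[Si](C)(C)OC1=C[C@H](C(C)=C)C[C@@H](O[Si](c2ccccc2)(c2ccccc2)C(C)(C)C)[C@H]1C | intermediate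
6 | diiodomethane | ICI | starting material
7 | siloxycyclopropane: 1-(trimethylsilyloxy)bicyclo[4.1.0]heptane from 5, three-membered ring C1–C5–C6, both ring-fusion diastereomers | C[Si](C)(C)OC12CC1[C@H](C(C)=C)C[C@@H](O[Si](c3ccccc3)(c3ccccc3)C(C)(C)C)[C@H]2C | intermediate (not isolated)
8 | β-chloro ketone: 3-chloro-6-(tert-butyldiphenylsilyloxy)-7-methyl-4-(prop-1-en-2-yl)cycloheptan-1-one, chloride on skeleton C6, both epimers | O=C1CC(Cl)[C@H](C(C)=C)C[C@@H](O[Si](c2ccccc2)(c2ccccc2)C(C)(C)C)[C@H]1C | intermediate (not isolated)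
9 | (4R,6R,7R)-6-(tert-butyldiphenylsilyloxy)-7-methyl-4-(prop-1-en-2-yl)cyclohept-2-en-1-one | O=C1C=C[C@H](C(C)=C)C[C@@H](O[Si](c2ccccc2)(c2ccccc2)C(C)(C)C)[C@H]1C | intermediate
10 | (4R,6R,7R)-6-(tert-butyldiphenylsilyloxy)-4-(3-chloroprop-1-en-2-yl)-7-methylcyclohept-2-en-1-one | O=C1C=C[C@H](C(CCl)=C)C[C@@H](O[Si](c2ccccc2)(c2ccccc2)C(C)(C)C)[C@H]1C | intermediate
11 | 2-[(1R,5R,6R)-6-(tert-butyldiphenylsilyloxy)-5-methyl-4-oxocyclohept-2-en-1-yl]prop-2-enal | O=C1C=C[C@H](C(C=O)=C)C[C@@H](O[Si](c2ccccc2)(c2ccccc2)C(C)(C)C)[C@H]1C | intermediate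
12 | 2-[(1R,5R,6R)-6-(tert-butyldiphenylsilyloxy)-5-methyl-4-oxocyclohept-2-en-1-yl]prop-2-enoic acid | O=C1C=C[C@H](C(C(=O)O)=C)C[C@@H](O[Si](c2ccccc2)(c2ccccc2)C(C)(C)C)[C@H]1C | intermediate
13 | epoxy acid: 5β,6β-epoxide of 12 | O=C1[C@H]2O[C@H]2[C@H](C(C(=O)O)=C)C[C@@H](O[Si](c3ccccc3)(c3ccccc3)C(C)(C)C)[C@H]1C | intermediate (not isolated)
14 | hydroxy lactone ketone: C1 ketone, 5β-hydroxy, 6α-O/7α-C11 cis-fused α-methylene-γ-lactone, 9β-OTBDPS, 10β-methyl | C=C1C(=O)O[C@@H]2[C@H]1C[C@@H](O[Si](c3ccccc3)(c3ccccc3)C(C)(C)C)[C@@H](C)C(=O)[C@H]2O | intermediate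
15 | isovaleric acid (3-methylbutanoic acid) | CC(C)CC(=O)O | starting material
16 | 5-O-isovalerate of 14 (10β-methyl) | C=C1C(=O)O[C@@H]2[C@H]1C[C@@H](O[Si](c3ccccc3)(c3ccccc3)C(C)(C)C)[C@@H](C)C(=O)[C@H]2OC(=O)CC(C)C | intermediate
17 | C10 epimer of 16 (10α-methyl) | C=C1C(=O)O[C@@H]2[C@H]1C[C@@H](O[Si](c3ccccc3)(c3ccccc3)C(C)(C)C)[C@H](C)C(=O)[C@H]2OC(=O)CC(C)C | intermediate
18 | 1-methylidene compound from 17 | C=C1C(=O)O[C@@H]2[C@H]1C[C@@H](O[Si](c3ccccc3)(c3ccccc3)C(C)(C)C)[C@H](C)C(=C)[C@H]2OC(=O)CC(C)C | intermediate
19 | diol: 1α-hydroxy, 1β-hydroxymethyl | C=C1C(=O)O[C@@H]2[C@H]1C[C@@H](O[Si](c3ccccc3)(c3ccccc3)C(C)(C)C)[C@H](C)[C@@](O)(CO)[C@H]2OC(=O)CC(C)C | intermediate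
20 | α-hydroxy aldehyde: 1α-hydroxy, 1β-formyl | C=C1C(=O)O[C@@H]2[C@H]1C[C@@H](O[Si](c3ccccc3)(c3ccccc3)C(C)(C)C)[C@H](C)[C@@](O)(C=O)[C@H]2OC(=O)CC(C)C | intermediate
21 | 1-propynylmagnesium bromide | CC#C[Mg]Br | starting material
22 | propargylic diol: 1α-hydroxy, 1β-(1-hydroxybut-2-yn-1-yl), both C2 epimers | C=C1C(=O)O[C@@H]2[C@H]1C[C@@H](O[Si](c3ccccc3)(c3ccccc3)C(C)(C)C)[C@H](C)[C@@](O)(C(O)C#CC)[C@H]2OC(=O)CC(C)C | intermediate
23 | triol: 22 without the silyl group (9β-hydroxy) | C=C1C(=O)O[C@@H]2[C@H]1C[C@@H](O)[C@H](C)[C@@](O)(C(O)C#CC)[C@H]2OC(=O)CC(C)C | intermediate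
24 | ynone: 1β-but-2-ynoyl, 1α,9β-dihydroxy | C=C1C(=O)O[C@@H]2[C@H]1C[C@@H](O)[C@H](C)[C@@](O)(C(=O)C#CC)[C@H]2OC(=O)CC(C)C | intermediate
25 | CNP0186412.2, (1S,5S,6R,7S,9R,10S) in skeleton numbering: 1α,9β-dihydroxy, 1β-[(Z)-but-2-enoyl], 5β-isovaleryloxy, 10α-methyl, 6α,7α-fused α-methylene-γ-lactone | C=C1C(=O)O[C@@H]2[C@H]1C[C@@H](O)[C@H](C)[C@@](O)(C(=O)/C=C\C)[C@H]2OC(=O)CC(C)C | target

Total step count: 18
Longest linear sequence: 18 steps, from (R)-carvone 1 to 25; 6, 15 and 21 are bought and enter in steps 5, 10 and 15.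

Steps most likely to fail

Step 13. Osmium may attack the exocyclic alkene on the wrong (β) face, because the faces of C1 are flanked almost symmetrically (C5 ester and C9 silyl ether on β, C10 methyl and lactone oxygen on α), and the lactone methylene may be dihydroxylated in competition. The fallback uses the fact that adding oxygen to the alkene and adding carbon to the ketone are complementary at C1: a face that is wrong for oxygen on 18 is right for carbon on 17. It sets out from ketone 17: vinylmagnesium bromide with CeCl3 (THF, −78 °C) should add from that face and give the tertiary allylic alcohol F1 with C2 on the β face and the hydroxyl α. Ozonolysis of the electron-rich vinyl group (O3, CH2Cl2/MeOH, −78 °C, Sudan red as end-point indicator, then Me2S) then gives aldehyde 20, where the route is rejoined.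

Step 11. The equilibration at C10 may stall or settle on the wrong side, and the acid may cause β-elimination of the C9 silyloxy group or of the lactone oxygen. The fallback equilibrates with base in a bicycle whose C6 oxygen is an ether, a poor leaving group, and oxidises that ether to the lactone afterwards. It sets out from enal 11: NaBH4 (MeOH/CH2Cl2, −78 °C) should reduce only the aldehyde and give the allylic alcohol F2. Epoxidation of the enone (H2O2, NaOH) and acid-catalysed 5-exo opening of the epoxide at C6 by the primary hydroxyl (CSA) give the cis-fused 3-methylenetetrahydrofuran hydroxy ketone F3. Steglich acylation with 15 gives the isovalerate F4, and DBU (toluene, rt) should equilibrate C10 to the 10α-methyl epimer F5. Allylic oxidation of the ether methylene C12 with CrO3 and 3,5-dimethylpyrazole (CH2Cl2, −20 °C) then gives lactone 17, where the route is rejoined.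

Step 18. The hydrogenation may run on to the saturated ketone, isomerise the (Z)-enone to the (E)-enone, or reduce or shift the lactone methylene. The fallback brings in the (Z)-alkene ready-made and sets out from aldehyde 20: Nozaki–Hiyama–Kishi coupling with (Z)-1-iodoprop-1-ene (CrCl2, NiCl2 cat., DMF) should give the (Z)-allylic alcohol F6 with the alkene geometry retained. Dess–Martin periodinane (NaHCO3, CH2Cl2) oxidises it to the (Z)-enone silyl ether F7, and HF·pyridine removes the silyl group to give 25.

Further compounds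
F1 | step 13 | tertiary allylic alcohol: 1α-hydroxy, 1β-vinyl adduct of ketone 17 | C=C1C(=O)O[C@@H]2[C@H]1C[C@@H](O[Si](c3ccccc3)(c3ccccc3)C(C)(C)C)[C@H](C)[C@@](O)(C=C)[C@H]2OC(=O)CC(C)C
F2 | step 11 | allylic alcohol: (4R,6R,7R)-6-(tert-butyldiphenylsilyloxy)-4-(3-hydroxyprop-1-en-2-yl)-7-methylcyclohept-2-en-1-one | O=C1C=C[C@H](C(CO)=C)C[C@@H](O[Si](c2ccccc2)(c2ccccc2)C(C)(C)C)[C@H]1C
F3 | step 11 | tetrahydrofuran hydroxy ketone: C1 ketone, 5β-hydroxy, 6α-O/7α-C11 cis-fused 3-methylenetetrahydrofuran, 9β-OTBDPS, 10β-methyl | C=C1CO[C@@H]2[C@H]1C[C@@H](O[Si](c3ccccc3)(c3ccccc3)C(C)(C)C)[C@@H](C)C(=O)[C@H]2O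
F4 | step 11 | 5-O-isovalerate of F3 (10β-methyl) | C=C1CO[C@@H]2[C@H]1C[C@@H](O[Si](c3ccccc3)(c3ccccc3)C(C)(C)C)[C@@H](C)C(=O)[C@H]2OC(=O)CC(C)C
F5 | step 11 | C10 epimer of F4 (10α-methyl) | C=C1CO[C@@H]2[C@H]1C[C@@H](O[Si](c3ccccc3)(c3ccccc3)C(C)(C)C)[C@H](C)C(=O)[C@H]2OC(=O)CC(C)C
F6 | step 18 | (Z)-allylic alcohol: 1α-hydroxy, 1β-[(Z)-1-hydroxybut-2-en-1-yl], 9β-OTBDPS, both C2 epimers | C=C1C(=O)O[C@@H]2[C@H]1C[C@@H](O[Si](c3ccccc3)(c3ccccc3)C(C)(C)C)[C@H](C)[C@@](O)(C(O)/C=C\C)[C@H]2OC(=O)CC(C)C
F7 | step 18 | (Z)-enone silyl ether: 9-O-TBDPS ether of 25 | C=C1C(=O)O[C@@H]2[C@H]1C[C@@H](O[Si](c3ccccc3)(c3ccccc3)C(C)(C)C)[C@H](C)[C@@](O)(C(=O)/C=C\C)[C@H]2OC(=O)CC(C)C
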